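I start from the amounts charged: each Q that goes takes one J with it, and it ends as D or as X.

| flask | Q | J | remark | time |
|---|---|---|---|---|
| north-west | 1.5 M | 0.53 M | run made earlier |  |
| west | 1.5 M | 0.89 M | run made earlier |  |
| south | 1.5 M | 1.7 M | run made earlier |  |
| epsilon | 1.5 M | 1.58 M |  | 2.0 min |
| zeta | 1.0 M | 0.500 M |  | 2.0 min |

- north-west (time / s: D / %, Q / %): 10.0: 5.6, 94.0; 12.0: 5.5, 95.7; 25.0: 9.1, 91.2; 60.0: 12.9, 82.6
- west (time / s: D / %, Q / %): 15.0: 9.5, 88.1; 30.0: 13.0, 80.7; 50.0: 19.4, 77.1; 60.0: 20.4, 72.5
- south (time / s: D / %, Q / %): 15.0: 17.3, 81.8; 30.0: 25.6, 69.3; 50.0: 31.1, 62.3; 60.0: 30.2, 60.6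

(each reading ± 1 percentage point)

- steps thought possible: Q + J -> D; 2 J -> E; D <-> X

- the flask that ends with the higher amount of D, in percent of the Q charged, or "neither" when 2 percentage points or less lies between them (epsilon / zeta / neither)
- final D, as a percentage of the Q charged, in epsilon
- final D, as a percentage of the Q charged, in zeta

So I write the balance of J, which is the limiting reagent in zeta: J charged equals J still there, plus J taken by Q, plus J lost in pairs to E. I call the fraction of the charged J that Q has taken the catch, and the last reading of the west run gives 0.463. The north-west run gives 0.492 and the south run 0.348, so the catch read at the last reading is lower in the south run than in the north-west run. But these readings stop at 60.0 s, while the new flasks run 2.0 min, so the catch in the new flasks is an estimate, and I commit to the west value for both as a rough middle.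

Q lost, as a fraction of its charge, is the catch times J charged over Q charged: 48.8% in epsilon and 23.2% in zeta. In the south run, a quarter of the lost Q is missing from D at the last reading, and I let that grow to a third by the end. That leaves D at 32.5% in epsilon and 15.4% in zeta, so I expect epsilon to end higher.

The forecast says epsilon, with 31% (26% to 37%) in epsilon and 18% (14% to 22%) in zeta, on the ground that “percent of Q scales with J/Q”, and its zeta stands higher than mine.

The higher flask is epsilon, with D at 31.7% in epsilon and 18.1% in zeta.

    Q + J → D (k = 0.0110 M⁻¹ s⁻¹)
    2 J → E (k = 0.00840 M⁻¹ s⁻¹)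
    D ⇌ X (K = 0.710, k = 0.00890 s⁻¹)

Beside that D, epsilon holds X at 15.8% at the end. The catch comes to 0.450 in epsilon and 0.528 in zeta, against my 0.463. The neighbour of epsilon charged with 2.7 M of J has a catch of 0.335, and its D ends at 39.8%.

The readings stem from a simulated flask for an exercise, and the scatter is random.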